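The runs were generated by integration for an exercise; the scatter is artificial.

The question is how the excess of left-handed product, meaning the difference of the two products over their sum, ranks across the flasks at both times.

- ranking by excess of left-handed product over right-handed product, from high to low, at 6.0 min (blue / green / grey / ochre / amber)
- the same order at 20 s (blue / green / grey / ochre / amber)
- the excess of left-handed product over right-handed product of the flask you put first, at 6.0 min
- the excess of left-handed product over right-handed product of the flask you put last, at 6.0 min

| setting | noon | summer | blue | green | grey | ochre | amber |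
|---|---|---|---|---|---|---|---|
| left-handed substrate | 0.050 M | 0.050 M | 0.050 M | 0.050 M | 0.050 M | 0.050 M | 0.050 M |
| right-handed substrate | 0.050 M | 0.050 M | 0.050 M | 0.050 M | 0.050 M | 0.050 M | 0.050 M |
| partner | 0.15 M | 0.15 M | 0.150 M | 0.150 M | 0.150 M | 0.150 M | 0.150 M |
| protic impurity | 0.025 M | 0.025 M | 0.0250 M | 0.0250 M | 0.0250 M | 0.0250 M | 0.0250 M |
| catalyst | 1.7 mM | 5.2 mM | 15 mM | 4.1 mM | 3.0 mM | 1.5 mM | 8.0 mM |
| remark | run made earlier | run made earlier |  |  |  |  |  |
| time |  |  | 6.0 min | 6.0 min | 6.0 min | 6.0 min | 6.0 min |

| run | time / min | left-handed product / % | right-handed product / % | left-handed substrate / % |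
|---|---|---|---|---|
| noon | 0.500 | 14 | 6 | 36 |
| noon | 0.833 | 21 | 8 | 28 |
| noon | 1.50 | 22 | 10 | 25 |
| noon | 3.00 | 35 | 18 | 16 |
| noon | 6.00 | 43 | 24 | 8 |
| summer | 1.33 | 41 | 20 | 8 |
| summer | 2.50 | 45 | 29 | 6 |
| summer | 4.00 | 49 | 35 | 3 |
| summer | 5.00 | 48 | 40 | 0 |
| summer | 6.00 | 48 | 40 | 2 |

(each reading ± 1.5 percentage points)

- catalyst is single-handed; left-handed substrate and right-handed substrate are mirror images of each other, charged as a racemate, each of them at the stated concentration

Start from the end state. The partner charged, 0.150 M, is more than both substrates and the impurity need if each takes one partner, so a flask left long enough should lose its excess. The excess therefore tells how far each of these flasks, alike but for catalyst, has gone.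

Take the main step first. If catalyst and partner use each substrate in proportion to its own amount, the logarithms of the parts left keep a fixed ratio, whatever the speed. Noon's right-handed product at 6.00 min reads as 52.0% of its right-handed substrate left, and with the left-handed substrate read there this gives the selectivity factor, the ratio of the two logarithms of the parts left, each of its own charge, a reading with its scatter:

s = ln(left-handed part left) / ln(right-handed part left) = 2.80

Summer at 2.50 min gives 2.44, which is near it given a scatter of 1.5 percentage points. With x the right-handed part left:

excess = (x − x^s) / (2 − x − x^s)

So the depth, −ln x, of a flask gives its excess, as long as s holds. Noon's first speed, 0.256 /min, scaled to ochre's catalyst and held for 6.0 min, gives depth 1.35 and an excess of 13.7%.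

Now add the slowing. Noon reads depth 0.654, less than that speed gives, and this depth scaled to ochre's catalyst gives an estimate of 56.2% left and an excess of 29.3%.

Then add the rest. Summer's depth at 6.00 min, 1.61, held against noon's, reads as catalyst to the power 0.806. That gives ochre 55.4% left and an excess of 28.9%, and blue 2.29% left and an excess of 1.15%. At fixed s excess falls as x falls, and summer at 1.33 min reads more right-handed product than noon at 1.50 min, so you rank by catalyst, lowest first, at 20 s as well, although that time lies before the first reading.

The forecast gave ochre > grey > green > amber > blue at 6.0 min and ochre > grey > green > amber > blue at 20 s, with 30% (26% to 34%) for ochre and 2% (0.3% to 5%) for blue, holding that the selectivity “does not change detectably with catalyst loading or time”.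

The flasks give ochre > grey > green > amber > blue at 6.0 min and ochre > grey > green > amber > blue at 20 s, with 28.3% for ochre and 1.63% for blue.

    partner + catalyst + left-handed substrate → catalyst + left-handed product (k = 3600 /M²/min)
    partner + protic impurity → quenched reagent (k = 3.80 /M/min)
    partner ⇌ dormant form (K = 0.890, k = 1.40 /min)
    partner + catalyst + right-handed substrate → catalyst + right-handed product (k = 1300 /M²/min)

In ochre the passing of partner into dormant form has a forward half-life of 0.50 min, forward step alone, shorter than the 2.6 min of the left-handed main step with charges held. Half of its turnover up to 6.0 min is done by 0.0930 min, against 1.16 min for that main step. For ochre's neighbour with 0.0026 M of catalyst, the reckoning gives 39.8% of the right-handed substrate left and, with s, an excess of 21.1%. The computed flask gives 21.1%.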